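## The problem

The target is a heliangolide. Germacrane numbering is used throughout: C1–C10 form the ring, C11–C13 are the lactone carbons on C7, C14 sits on C10 and C15 on C4. α and β refer to the usual drawing with H-7 α.

The ten-membered carbocycle carries a ring-cis C4=C5 double bond, an α-methylene-γ-lactone trans-fused at C6/C7 (C12 to the 6α-oxygen), and a trans 1β,10α-epoxide whose C10 also bears the C14 hydroxymethyl group. There are seven stereocentres: C1, C3, C6, C7, C8, C10 and C2′ of the (S)-2-methylbutanoate. C6, C7 and C8 are contiguous and can relay into each other. C3 is insulated by C2 and the sp2 atoms C4/C5 and must come from the starting material. The epoxide is remote and is best set by a reagent. C2′ is bought.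

Two secondary oxygens, on C6 and C8, flank C7 and compete for C12, so the lactone regiochemistry (6α,12 against 8β,12) is a problem of its own. The exocyclic methylene is a Michael acceptor. The epoxide faces C4=C5 across the ring and opens transannularly under acid. The ester α-centre epimerises under strong base. All three therefore have to come late.

End-to-end closure of a ten-membered ring with two defined alkene geometries is unattractive. The arc C1–C6, with ring-cis C4=C5 bearing C15, oxygen on C3 and the C9=C10(C14) unit on C1, is an oxygen-transposed p-menthane. C8–C9 is exactly the bond a [3,3] shift across C1–C6 of a 1,2-dialkenylcyclohexenol would form. The large ring can thus be made by ring expansion of a carvone-derived cyclohexene.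

## Retrosynthesis

**Epoxide and C3 silyl ether (30 ⇐ 29 ⇐ 28).** The C1–O and C10–O bonds of the oxirane are cut last, after removal of the C3 silyl group from 29. The epoxide is the most acid-labile group and its precursor, allylic alcohol 28, is a substrate for Sharpless epoxidation. Cutting it earlier would expose it to enolate and acylation chemistry. The forward step must deliver oxygen to one face of the ring-trans C1=C10 of 28 while the C3 hydroxyl stays masked, so that only the C14 alcohol directs.

**Ester and exocyclic methylene (28 ⇐ 27 ⇐ 24 + 25; 24 ⇐ 21).** The C8–O acyl bond to acid 25 and the C11=C13 bond are cut next, after the PMB ether of 27 is restored. Methylenation of 21 precedes esterification so that no base meets the epimerisable ester. Alcohol 21 has no Michael acceptor and no side chain. The forward steps ask for enolisation of a lactone beside a free hydroxyl and for acylation of a hindered 8β-alcohol without epimerising the acid.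

**Lactone transposition and oxidation level (21 ⇐ 20 ⇐ 19 ⇐ 18 ⇐ 17).** The O6–C12 acyl bond is cut and C12 is returned to O8, giving the cis-fused 8β,12-olide 20. The C6–H bond is then cut (ketone 19) and C12 is taken back through lactol 18 to the methyl acetal 17. This accepts that the rearrangement delivers C12 tied to O8. Cutting C6–O directly would require an allylic oxidation of a ten-membered ring. The forward sequence asks for hydride delivery to one face of C6 and for acyl transfer from O8 to O6.

**Ring expansion (17 ⇐ 14).** C8–C9 is cut and C1–C6 is re-formed, the retro-oxy-Cope. This single cut removes the ten-membered ring, both alkene geometries and the C7/C8 stereocentres. What remains is cyclohexenol 14 with three stereocentres, all traceable to carvone. No other cut of the ring does this without a macrocyclisation. The forward step needs a chair transition state through the two exocyclic alkenyl groups of the trans isomer.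

**Tertiary carbinol (14 ⇐ 8 + 12).** The C6–C7 bond is cut to enone 8 and the vinyl bromide 12, which is used as its lithium reagent 13. This is the only disconnection that joins the two halves at a carbonyl. It asks for 1,2-addition trans to the substituent on C1.

**Enone from the chiral pool (8 ⇐ 7 ⇐ 6 ⇐ 4 ⇐ 3 ⇐ 2 ⇐ 1).** No skeletal bond is cut. The C6 carbonyl is traced to an allylic C–H of silyl ether 7. The C3 oxygen comes by Wharton transposition of epoxy ketone 4 (giving alcohol 6), and the C14 ether by chlorination and etherification of (S)-carvone 1 via 2 and 3. The C14 oxygen is installed while the ring alkene is still a deactivated enone. It is an ether before the C6 ketone exists, because a free C14 hydroxyl or halide next to that ketone would cyclise towards a furan. The Wharton step interchanges the two ring methylene arms, which is why the (S)-enantiomer of carvone gives the required C1 configuration.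

**Enol ether partner (12 ⇐ 10 ⇐ 9).** The C–Br bond and the enol ether double bond are traced to 2,5-dimethoxytetrahydrofuran 9 through 10. The acetal keeps C12 at the aldehyde oxidation level and is inert to organolithium and KH.

## Roads not taken

**Alternative 1:** The cut is C9–C10 together with C8–O. In the forward step NaOCl converts the C10 aldoxime of the open-chain lactone A2 into a nitrile oxide. This adds to the vinyl group on C7 and closes the ten-membered ring as the bridged isoxazoline A1.
- Merits: ring closure and the C8 oxygen come in one operation, and the 6α,12-lactone is already in place, so no acyl transfer between O8 and O6 is needed. In this respect it is better than the chosen plan.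
- Weak points: in A1, C10 is the isoxazoline carbon, so C14 is absent and C1 carries only a silyloxy group. After N–O cleavage, C14 must be added to a ten-membered ketone and the C1/C10 oxygens turned into the epoxide. These are two new stereo-determining events in a flexible ring with no control element. The cycloaddition is a true macrocyclisation, must run in the bridged mode and competes with nitrile oxide dimerisation. C8 is set by a macrocyclic transition state.
- Comparison: the chosen plan sets C8 by chirality transfer through a chair, brings C14 along from carvone and delivers an allylic alcohol of defined geometry for reagent-controlled epoxidation.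

**Alternative 2:** The cut is C6–O and C3–O. In the forward step Pd(OAc)2 (divalent palladium), benzoquinone and LiOAc in chloride-free AcOH add the C12 acid of triene acid A4 to C6 and acetate to C3 across the C3=C4–C5=C6 diene, giving A3.
- Merits: both allylic oxygens and the lactone arrive late, their 1,4-relationship is set by the mechanism, and A3 already carries methylene and ester. Its endgame is shorter and more redox-economic than the chosen one.
- Weak points: the burden shifts to A4, a ten-membered ring with three double bonds and two stereocentres, whose construction the step does not address. The π-allyl regiochemistry on an unsymmetrical 4-methyl diene in a medium ring is uncertain. The acrylic acid and the C1=C10 alkene offer competing sites. The C3 acetate must later be cleaved beside the C8 ester and the lactone.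
- Comparison: the chosen plan pays with a longer endgame, but it makes the ring, and it takes the C3 oxygen from the starting material.

**Alternative 3:** The cut is C1–C10 and C1–O. In the forward step LiN(SiMe3)2 deprotonates the thiolanium salt A6. The ylide adds to the C10 ketone and the alkoxide displaces tetrahydrothiophene, closing ring and oxirane in A5.
- Merits: ring and epoxide are made together, the lactone is already on C6, and no late epoxidation or transposition is needed. If it worked with the right facial sense it would be the shortest endgame of all.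
- Weak points: this is an intermolecular-type C–C bond formation closing a ten-membered ring. The base must form a non-stabilised ylide beside lactone α-protons. Deprotonation can occur on either side of sulfur. The configurations of C1 and C10 depend on a macrocyclic transition state with no reagent control.
- Comparison: the chosen plan needs three more steps at the end, but the ring is formed unimolecularly and stereospecifically, and the epoxide is set by a tartrate.

Key step: step 10

Assumption: the acetal carbon C12 in 10–18 and C11 in 22 and 23 are carried as mixtures of epimers; both end as sp2 carbons, so this is without consequence.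

Remark: the ring-trans C1=C10 bond (C2 and C9 on opposite sides) has the CIP descriptor Z once C14 bears oxygen, because C14 then outranks C9.

## Route

Step 1
Reactants: 1 (S)-(+)-carvone
Product: 2 (S)-5-(3-chloroprop-1-en-2-yl)-2-methylcyclohex-2-en-1-one
Conditions: Ca(OCl)2, CO2 (solid), CH2Cl2/H2O, 0 °C
Reagents that add atoms: calcium hypochlorite, [Ca+2].[O-]Cl.[O-]Cl
Why: Ene-type allylic chlorination by HOCl formed in the flask occurs at the electron-rich 1,1-disubstituted alkene, while the enone double bond is deactivated. The stereocentre is not touched.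

Step 2
Reactants: 2 (S)-5-(3-chloroprop-1-en-2-yl)-2-methylcyclohex-2-en-1-one
Product: 3 (S)-5-{3-[(4-methoxybenzyl)oxy]prop-1-en-2-yl}-2-methylcyclohex-2-en-1-one
Conditions: 4-MeOC6H4CH2OH, AgOTf, 2,6-di-tert-butyl-4-methylpyridine, 4 Å MS, CH2Cl2, −20 °C → rt, dark
Reagents that add atoms: 4-methoxybenzyl alcohol, COc1ccc(CO)cc1
Why: Silver-assisted Williamson-type alcoholysis of the allylic chloride runs without base, so the enolisable enone is not disturbed. The 2-substituted allyl unit is symmetrical, so no regiochemical issue arises, and the hindered pyridine traps the acid.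

Step 3
Reactants: 3 (S)-5-{3-[(4-methoxybenzyl)oxy]prop-1-en-2-yl}-2-methylcyclohex-2-en-1-one
Product: 4 (1S,4S,6S)-4-{3-[(4-methoxybenzyl)oxy]prop-1-en-2-yl}-1-methyl-7-oxabicyclo[4.1.0]heptan-2-one
Conditions: 30% H2O2, NaOH (cat.), MeOH, 0 °C
Reagents that add atoms: hydrogen peroxide, OO
Why: Nucleophilic (Weitz–Scheffer) epoxidation attacks only the enone. Hydroperoxide adds anti to the side chain, as is usual for carvone, which sets the future C3 oxygen trans to C1.

Step 4
Reactants: 4 (1S,4S,6S)-4-{3-[(4-methoxybenzyl)oxy]prop-1-en-2-yl}-1-methyl-7-oxabicyclo[4.1.0]heptan-2-one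
Product: 6 (1S,5R)-5-{3-[(4-methoxybenzyl)oxy]prop-1-en-2-yl}-2-methylcyclohex-2-en-1-ol, via epoxy hydrazone 5 (not isolated)
Conditions: N2H4·H2O, AcOH (cat.), MeOH, 0 °C → rt
Reagents that add atoms: none
Why: Wharton transposition: the hydrazone opens the epoxide to a vinyldiazene that loses N2. The C–O bond at the former β-carbon is never broken, so the hydroxyl stays trans to the side chain (C3 S).

Step 5
Reactants: 6 (1S,5R)-5-{3-[(4-methoxybenzyl)oxy]prop-1-en-2-yl}-2-methylcyclohex-2-en-1-ol
Product: 7 tert-butyldimethylsilyl ether of 6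
Conditions: TBSCl, imidazole, DMF, rt
Reagents that add atoms: tert-butyldimethylsilyl chloride, CC(C)(C)[Si](C)(C)Cl
Why: Standard silylation of a secondary allylic alcohol. The silyl ether is trans to the later C6 alkoxide across the ring and cannot migrate to it.

Step 6
Reactants: 7 tert-butyldimethylsilyl ether of 6
Product: 8 (4S,6R)-4-[(tert-butyldimethylsilyl)oxy]-6-{3-[(4-methoxybenzyl)oxy]prop-1-en-2-yl}-3-methylcyclohex-2-en-1-one
Conditions: CrO3, 3,5-dimethylpyrazole, CH2Cl2, −20 °C
Reagents that add atoms: chromium trioxide, O=[Cr](=O)=O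
Why: Allylic oxidation with the CrO3–dimethylpyrazole complex takes the ring CH2 next to the CH end of the trisubstituted alkene, as in the 7-oxidation of Δ5-steroids. This gives the β,β-disubstituted enone; the low temperature is chosen to spare the benzylic ether.

Step 7
Reactants: 9 2,5-dimethoxytetrahydrofuran
Product: 10 2-methoxy-2,3-dihydrofuran
Conditions: TMSOTf (1.0 equiv), iPr2NEt, CH2Cl2, −20 → 0 °C
Reagents that add atoms: none
Why: Silyl-triflate-mediated conversion of a methyl acetal into an enol ether: ionisation of one methoxy group and deprotonation of the oxocarbenium ion by the amine. One equivalent of silyl triflate limits the second elimination to furan.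

Step 8
Reactants: 10 2-methoxy-2,3-dihydrofuran
Product: 12 4-bromo-2-methoxy-2,3-dihydrofuran, via 2,3-dibromo-5-methoxytetrahydrofuran 11 (not isolated)
Conditions: Br2, CH2Cl2, −78 °C; then Et3N, −78 °C → rt
Reagents that add atoms: bromine, BrBr
Why: Bromine adds to the enol ether and the labile anomeric bromide is lost with the adjacent proton. This is the standard bromination–dehydrobromination route to β-bromo cyclic enol ethers.

Step 9
Reactants: 8 (4S,6R)-4-[(tert-butyldimethylsilyl)oxy]-6-{3-[(4-methoxybenzyl)oxy]prop-1-en-2-yl}-3-methylcyclohex-2-en-1-one; 12 4-bromo-2-methoxy-2,3-dihydrofuran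
Product: 14 (1R,4S,6R)-4-[(tert-butyldimethylsilyl)oxy]-1-(5-methoxy-4,5-dihydrofuran-3-yl)-6-{3-[(4-methoxybenzyl)oxy]prop-1-en-2-yl}-3-methylcyclohex-2-en-1-ol, via (5-methoxy-4,5-dihydrofuran-3-yl)lithium 13 (not isolated)
Conditions: 12, t-BuLi (2 equiv), THF, −78 °C; then added to 8 precomplexed with CeCl3, THF, −78 °C
Reagents that add atoms: none
Why: Bromine–lithium exchange gives the β-lithio enol ether, which is kept cold to avoid fragmentation to an alkynyl alkoxide. It adds 1,2 to the CeCl3-activated enone, which suppresses enolisation. The bulky sp2 nucleophile should enter trans to the substituent on C1, as is general for 6-substituted cyclohex-2-enones, giving the trans-dialkenyl carbinol.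

Step 10
Reactants: 14 (1R,4S,6R)-4-[(tert-butyldimethylsilyl)oxy]-1-(5-methoxy-4,5-dihydrofuran-3-yl)-6-{3-[(4-methoxybenzyl)oxy]prop-1-en-2-yl}-3-methylcyclohex-2-en-1-ol
Product: 17 3β-(tert-butyldimethylsilyloxy)-12-methoxy-14-(4-methoxybenzyloxy)-8β,12-epoxy-13-norgermacra-1(10),4-dien-6-one (4,5 ring-cis; 1(10) ring-trans; H-7 and H-8 both α), via potassium alkoxide 15 (not isolated), via potassium enolate 16 (not isolated)
Conditions: KH, 18-crown-6, THF, 0 °C → rt; then AcOH/THF, −78 °C
Reagents that add atoms: none
Why: Anionic oxy-Cope rearrangement: KH with 18-crown-6 gives the dissociated alkoxide 15, whose [3,3] shift over C8=C7–C6–C1–C10=C9 forms C8–C9 and breaks C1–C6 to give dienolate 16; the closest known reaction type is the ring expansion of trans-1,2-dialkenylcyclohexenols to cyclodeca-1,5-dienones. The ten-membered ring is not closed end to end but arises by expansion of the cyclohexene by four atoms through a six-membered chair transition state fused trans to it, so no macrocyclisation entropy is paid. C8 is set by that chair: the configurations of C1 and C6 fix its absolute sense, the ring enol ether holds O8 equatorial and H8 axial, and the new bond to C9 therefore gives the 8β-oxygen (8R). C7 is set on the cold acidic quench, by protonation of 16 from the outer face of the ring in the conformation in which it is formed, which places H7 cis to H8 (cis-fused oxolane). The step needs the chair through the two exocyclic alkenyl groups and not a boat through the ring alkene; the trans arrangement with both ring bonds equatorial secures this, leaves C2 equatorial and so gives the ring-trans C1=C10, while C4=C5 is carried over unchanged. Loss of the C8 oxygen from 16 is held back because it would be a retro-5-endo-trig opening with the C8–O bond close to the nodal plane of the enolate.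

Step 11
Reactants: 17 3β-(tert-butyldimethylsilyloxy)-12-methoxy-14-(4-methoxybenzyloxy)-8β,12-epoxy-13-norgermacra-1(10),4-dien-6-one
Product: 18 3β-(tert-butyldimethylsilyloxy)-12-hydroxy-14-(4-methoxybenzyloxy)-8β,12-epoxy-13-norgermacra-1(10),4-dien-6-one (lactol)
Conditions: PPTS, acetone/H2O, 40 °C
Reagents that add atoms: water, O
Why: Mild acid hydrolysis of a 2-deoxyfuranoside-type methyl acetal. The secondary silyl ether and the benzylic ether tolerate pyridinium tosylate, and the five-membered lactol stays closed, which protects the β-oxygenated ketone.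

Step 12
Reactants: 18 3β-(tert-butyldimethylsilyloxy)-12-hydroxy-14-(4-methoxybenzyloxy)-8β,12-epoxy-13-norgermacra-1(10),4-dien-6-one
Product: 19 3β-(tert-butyldimethylsilyloxy)-14-(4-methoxybenzyloxy)-6-oxo-13-norgermacra-1(10),4-dien-8β,12-olide
Conditions: nPr4NRuO4 (cat.), N-methylmorpholine N-oxide, 4 Å MS, CH2Cl2, rt
Reagents that add atoms: none
Why: Ley–Griffith oxidation of a lactol to the γ-lactone under neutral conditions. No other free hydroxyl is present, and the absence of base avoids epimerisation at C7 and elimination of the C8 carboxylate.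

Step 13
Reactants: 19 3β-(tert-butyldimethylsilyloxy)-14-(4-methoxybenzyloxy)-6-oxo-13-norgermacra-1(10),4-dien-8β,12-olide
Product: 20 3β-(tert-butyldimethylsilyloxy)-6α-hydroxy-14-(4-methoxybenzyloxy)-13-norgermacra-1(10),4-dien-8β,12-olide
Conditions: NaBH4, CeCl3·7H2O, MeOH, −78 °C
Reagents that add atoms: none
Why: Luche 1,2-reduction of the ring-cis enone leaves the lactone alone. Hydride should enter from the outer face of the carbonyl, the face opposite to the one that C1 left in the rearrangement, which gives the 6α-alcohol (6R).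

Step 14
Reactants: 20 3β-(tert-butyldimethylsilyloxy)-6α-hydroxy-14-(4-methoxybenzyloxy)-13-norgermacra-1(10),4-dien-8β,12-olide
Product: 21 3β-(tert-butyldimethylsilyloxy)-8β-hydroxy-14-(4-methoxybenzyloxy)-13-norgermacra-1(10),4-dien-6α,12-olide
Conditions: DBU (cat.), CH2Cl2, rt
Reagents that add atoms: none
Why: Base-catalysed intramolecular transesterification through a five-membered tetrahedral intermediate. The trans-fused 6α,12-olide is the resting lactone of 8β-oxygenated germacranolides and heliangolides and is expected to be the thermodynamic product; no stereocentre changes.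

Step 15
Reactants: 21 3β-(tert-butyldimethylsilyloxy)-8β-hydroxy-14-(4-methoxybenzyloxy)-13-norgermacra-1(10),4-dien-6α,12-olide
Product: 24 3β-(tert-butyldimethylsilyloxy)-8β-hydroxy-14-(4-methoxybenzyloxy)germacra-1(10),4,11(13)-trien-6α,12-olide, via Mannich base 22 (not isolated), via ammonium iodide 23 (not isolated)
Conditions: LiN(iPr)2 (2.5 equiv), THF, −78 °C; CH2=NMe2+ I−, −78 → 0 °C; then MeI, MeOH, rt; then aq. NaHCO3, EtOAc
Reagents that add atoms: N,N-dimethylmethyleneiminium iodide, C=[N+](C)C.[I-]
Why: α-Methylenation through the alkoxide–enolate dianion: Mannich reaction with the iminium salt, quaternisation and β-elimination of trimethylamine. Any acyl transfer by the C8 alkoxide returns to the same 6α,12-olide, and its addition to the new methylene would be 5-endo.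

Step 16
Reactants: 24 3β-(tert-butyldimethylsilyloxy)-8β-hydroxy-14-(4-methoxybenzyloxy)germacra-1(10),4,11(13)-trien-6α,12-olide; 25 (S)-2-methylbutanoic acid
Product: 27 3β-(tert-butyldimethylsilyloxy)-14-(4-methoxybenzyloxy)-8β-[(2S)-2-methylbutanoyloxy]germacra-1(10),4,11(13)-trien-6α,12-olide, via mixed anhydride 26 (not isolated)
Conditions: 25, 2,4,6-Cl3C6H2COCl, Et3N, THF, rt; then 24, DMAP, toluene, rt
Reagents that add atoms: none
Why: Yamaguchi esterification acylates hindered secondary alcohols. A simple α-alkyl acid without an α-heteroatom is not expected to epimerise under these conditions, so C2′ comes unchanged from the chiral pool.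

Step 17
Reactants: 27 3β-(tert-butyldimethylsilyloxy)-14-(4-methoxybenzyloxy)-8β-[(2S)-2-methylbutanoyloxy]germacra-1(10),4,11(13)-trien-6α,12-olide
Product: 28 3β-(tert-butyldimethylsilyloxy)-14-hydroxy-8β-[(2S)-2-methylbutanoyloxy]germacra-1(10),4,11(13)-trien-6α,12-olide
Conditions: DDQ, CH2Cl2/pH 7 buffer, 0 °C
Reagents that add atoms: none
Why: Oxidative cleavage of the 4-methoxybenzyl ether under buffered, near-neutral conditions. Silyl ether, ester and α-methylene lactone are inert to the quinone.

Step 18
Reactants: 28 3β-(tert-butyldimethylsilyloxy)-14-hydroxy-8β-[(2S)-2-methylbutanoyloxy]germacra-1(10),4,11(13)-trien-6α,12-olide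
Product: 29 3β-(tert-butyldimethylsilyloxy)-1β,10α-epoxy-14-hydroxy-8β-[(2S)-2-methylbutanoyloxy]germacra-4,11(13)-dien-6α,12-olide
Conditions: Ti(OiPr)4, L-(+)-diethyl tartrate, t-BuOOH, 4 Å MS, CH2Cl2, −20 °C
Reagents that add atoms: tert-butyl hydroperoxide, CC(C)(C)OO
Why: Sharpless asymmetric epoxidation of the only free allylic alcohol. L-(+)-tartrate delivers oxygen to the face that gives the (1R,10S) epoxide, and this is also the exposed outer face of the ring-trans alkene. The electron-poor methylene and the masked C3 allylic system do not react.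

Step 19
Reactants: 29 3β-(tert-butyldimethylsilyloxy)-1β,10α-epoxy-14-hydroxy-8β-[(2S)-2-methylbutanoyloxy]germacra-4,11(13)-dien-6α,12-olide
Product: 30 1β,10α-epoxy-3β,14-dihydroxy-8β-[(2S)-2-methylbutanoyloxy]germacra-4,11(13)-dien-6α,12-olide (CNP0356520.3)
Conditions: HF·pyridine, pyridine, THF, 0 °C → rt
Reagents that add atoms: none
Why: Fluoride-mediated cleavage of the secondary silyl ether with pyridine as buffer keeps the medium too weakly acidic for transannular opening of the epoxide. Ester, lactone and methylene are unaffected.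

## Compound list

1 | (S)-(+)-carvone | CC1=CC[C@@H](CC1=O)C(C)=C | starting material
2 | (S)-5-(3-chloroprop-1-en-2-yl)-2-methylcyclohex-2-en-1-one | CC1=CC[C@@H](CC1=O)C(=C)CCl | intermediate
3 | (S)-5-{3-[(4-methoxybenzyl)oxy]prop-1-en-2-yl}-2-methylcyclohex-2-en-1-one | CC1=CC[C@@H](CC1=O)C(=C)COCc2ccc(OC)cc2 | intermediate
4 | (1S,4S,6S)-4-{3-[(4-methoxybenzyl)oxy]prop-1-en-2-yl}-1-methyl-7-oxabicyclo[4.1.0]heptan-2-one | C1C(=O)[C@@]2(C)O[C@H]2C[C@@H]1C(=C)COCc3ccc(OC)cc3 | intermediate
5 | hydrazone of 4 | C1C(=NN)[C@@]2(C)O[C@H]2C[C@@H]1C(=C)COCc3ccc(OC)cc3 | intermediate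
6 | (1S,5R)-5-{3-[(4-methoxybenzyl)oxy]prop-1-en-2-yl}-2-methylcyclohex-2-en-1-ol | C1C=C(C)[C@@H](O)C[C@@H]1C(=C)COCc2ccc(OC)cc2 | intermediate
7 | tert-butyldimethylsilyl ether of 6 | C1C=C(C)[C@@H](O[Si](C)(C)C(C)(C)C)C[C@@H]1C(=C)COCc2ccc(OC)cc2 | intermediate
8 | (4S,6R)-4-[(tert-butyldimethylsilyl)oxy]-6-{3-[(4-methoxybenzyl)oxy]prop-1-en-2-yl}-3-methylcyclohex-2-en-1-one | O=C1C=C(C)[C@@H](O[Si](C)(C)C(C)(C)C)C[C@@H]1C(=C)COCc2ccc(OC)cc2 | intermediate
9 | 2,5-dimethoxytetrahydrofuran | COC1CCC(OC)O1 | starting material
10 | 2-methoxy-2,3-dihydrofuran | COC1CC=CO1 | intermediate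
11 | 2,3-dibromo-5-methoxytetrahydrofuran | COC1CC(Br)C(Br)O1 | intermediate
12 | 4-bromo-2-methoxy-2,3-dihydrofuran | COC1CC(Br)=CO1 | intermediate
13 | (5-methoxy-4,5-dihydrofuran-3-yl)lithium | COC1CC([Li])=CO1 | intermediate
14 | (1R,4S,6R)-4-[(tert-butyldimethylsilyl)oxy]-1-(5-methoxy-4,5-dihydrofuran-3-yl)-6-{3-[(4-methoxybenzyl)oxy]prop-1-en-2-yl}-3-methylcyclohex-2-en-1-ol | O[C@]1(C2=COC(OC)C2)C=C(C)[C@@H](O[Si](C)(C)C(C)(C)C)C[C@@H]1C(=C)COCc3ccc(OC)cc3 | intermediate
15 | potassium alkoxide of 14 | [K+].[O-][C@]1(C2=COC(OC)C2)C=C(C)[C@@H](O[Si](C)(C)C(C)(C)C)C[C@@H]1C(=C)COCc3ccc(OC)cc3 | intermediate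
16 | potassium C6-enolate of 17 (C6=C7, oxygen cis to C8) | [K+].COC1C/C(=C(/[O-])\C=C(\C)[C@@H](O[Si](C)(C)C(C)(C)C)C/C=C(\COCc3ccc(OC)cc3)C2)[C@@H]2O1 | intermediate
17 | 3β-(tert-butyldimethylsilyloxy)-12-methoxy-14-(4-methoxybenzyloxy)-8β,12-epoxy-13-norgermacra-1(10),4-dien-6-one | O=C1/C=C(/C)[C@@H](O[Si](C)(C)C(C)(C)C)C/C=C(\COCc2ccc(OC)cc2)C[C@H]3OC(OC)C[C@@H]13 | intermediate
18 | 3β-(tert-butyldimethylsilyloxy)-12-hydroxy-14-(4-methoxybenzyloxy)-8β,12-epoxy-13-norgermacra-1(10),4-dien-6-one | O=C1/C=C(/C)[C@@H](O[Si](C)(C)C(C)(C)C)C/C=C(\COCc2ccc(OC)cc2)C[C@H]3OC(O)C[C@@H]13 | intermediate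
19 | 3β-(tert-butyldimethylsilyloxy)-14-(4-methoxybenzyloxy)-6-oxo-13-norgermacra-1(10),4-dien-8β,12-olide | O=C1/C=C(/C)[C@@H](O[Si](C)(C)C(C)(C)C)C/C=C(\COCc2ccc(OC)cc2)C[C@H]3OC(=O)C[C@@H]13 | intermediate
20 | 3β-(tert-butyldimethylsilyloxy)-6α-hydroxy-14-(4-methoxybenzyloxy)-13-norgermacra-1(10),4-dien-8β,12-olide | O[C@@H]1/C=C(/C)[C@@H](O[Si](C)(C)C(C)(C)C)C/C=C(\COCc2ccc(OC)cc2)C[C@H]3OC(=O)C[C@@H]13 | intermediate
21 | 3β-(tert-butyldimethylsilyloxy)-8β-hydroxy-14-(4-methoxybenzyloxy)-13-norgermacra-1(10),4-dien-6α,12-olide | C1C(=O)O[C@@H]2/C=C(/C)[C@@H](O[Si](C)(C)C(C)(C)C)C/C=C(\COCc3ccc(OC)cc3)C[C@@H](O)[C@@H]12 | intermediate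
22 | 13-(dimethylamino) Mannich base of 21 | CN(C)CC1C(=O)O[C@@H]2/C=C(/C)[C@@H](O[Si](C)(C)C(C)(C)C)C/C=C(\COCc3ccc(OC)cc3)C[C@@H](O)[C@@H]12 | intermediate
23 | trimethylammonium iodide of 22 | C[N+](C)(C)CC1C(=O)O[C@@H]2/C=C(/C)[C@@H](O[Si](C)(C)C(C)(C)C)C/C=C(\COCc3ccc(OC)cc3)C[C@@H](O)[C@@H]12.[I-] | intermediate
24 | 3β-(tert-butyldimethylsilyloxy)-8β-hydroxy-14-(4-methoxybenzyloxy)germacra-1(10),4,11(13)-trien-6α,12-olide | C=C1C(=O)O[C@@H]2/C=C(/C)[C@@H](O[Si](C)(C)C(C)(C)C)C/C=C(\COCc3ccc(OC)cc3)C[C@@H](O)[C@@H]12 | intermediate
25 | (S)-2-methylbutanoic acid | CC[C@H](C)C(=O)O | starting material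
26 | (S)-2-methylbutanoic 2,4,6-trichlorobenzoic anhydride | CC[C@H](C)C(=O)OC(=O)c1c(Cl)cc(Cl)cc1Cl | intermediate
27 | 3β-(tert-butyldimethylsilyloxy)-14-(4-methoxybenzyloxy)-8β-[(2S)-2-methylbutanoyloxy]germacra-1(10),4,11(13)-trien-6α,12-olide | C=C1C(=O)O[C@@H]2/C=C(/C)[C@@H](O[Si](C)(C)C(C)(C)C)C/C=C(\COCc3ccc(OC)cc3)C[C@@H](OC(=O)[C@@H](C)CC)[C@@H]12 | intermediate
28 | 3β-(tert-butyldimethylsilyloxy)-14-hydroxy-8β-[(2S)-2-methylbutanoyloxy]germacra-1(10),4,11(13)-trien-6α,12-olide | C=C1C(=O)O[C@@H]2/C=C(/C)[C@@H](O[Si](C)(C)C(C)(C)C)C/C=C(\CO)C[C@@H](OC(=O)[C@@H](C)CC)[C@@H]12 | intermediate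
29 | 3β-(tert-butyldimethylsilyloxy)-1β,10α-epoxy-14-hydroxy-8β-[(2S)-2-methylbutanoyloxy]germacra-4,11(13)-dien-6α,12-olide | C=C1C(=O)O[C@@H]2/C=C(/C)[C@@H](O[Si](C)(C)C(C)(C)C)C[C@H]3O[C@]3(CO)C[C@@H](OC(=O)[C@@H](C)CC)[C@@H]12 | intermediate
30 | 1β,10α-epoxy-3β,14-dihydroxy-8β-[(2S)-2-methylbutanoyloxy]germacra-4,11(13)-dien-6α,12-olide, (1R,3S,6R,7R,8R,10S), CNP0356520.3 | C=C1C(=O)O[C@@H]2/C=C(/C)[C@@H](O)C[C@H]3O[C@]3(CO)C[C@@H](OC(=O)[C@@H](C)CC)[C@@H]12 | target

## Step count and least certain steps

Total: 19 steps. Longest linear sequence: 17 steps from (S)-carvone (steps 1–6 and 9–19); steps 7 and 8 prepare the enol ether partner.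

**Step 10 (key step).** The most likely failure is loss of control at C7 on protonation of the enolate, if the ring relaxes to a second conformer before the quench. Base-induced elimination of the C8 oxygen or a competing boat pathway through the ring alkene are further possibilities, because the alkoxide and enolate are strongly basic and the enol ether partner is unusual. Fallback: a neutral thermal rearrangement. Setting out from 14, the tertiary alcohol is converted into its trimethylsilyl ether F1 (Me3SiOSO2CF3, 2,6-lutidine). This is heated in toluene in a sealed vessel to effect the siloxy-Cope shift to the trimethylsilyl enol ether F2. F2 is protonated separately at −78 °C with Bu4NF buffered by AcOH and returns to the route at 17.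

**Step 2.** Silver-induced ionisation of the allylic chloride may lead to self-condensation of the benzylic alcohol or to elimination instead of ether formation, because the cation-like intermediate is not very selective. Fallback: setting out from 2, the chloride is displaced with KOAc in DMF to give the allylic acetate F3. Methanolysis (K2CO3, MeOH) gives the allylic alcohol F4. Acid-catalysed etherification with 4-methoxybenzyl trichloroacetimidate returns to the route at 3.

**Step 6.** Competing hydrogen abstraction at the benzylic and allylic ether positions may erode chemoselectivity, because these C–H bonds are about as weak as the ring allylic ones. Fallback: a C–H-free oxidative transposition. Setting out from 7, the ring alkene is epoxidised with 3-chloroperbenzoic acid to the epoxide F5; either diastereomer serves. PhSeNa (from PhSeSePh and NaBH4) opens it at C5 to the hydroxy selenide F6. Oxidation with H2O2 and selenoxide elimination give the tertiary allylic alcohol F7. Babler–Dauben oxidative transposition with pyridinium chlorochromate returns to the route at 8.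

**Step 13.** Hydride delivery may be poorly face-selective or favour the 6β-alcohol, because the preference rests only on the ring conformation. Fallback: inversion instead of direct selection. Setting out from 19, a reduction that gives mainly the 6β-alcohol F8 is followed by Mitsunobu esterification with 4-nitrobenzoic acid (PPh3, diisopropyl azodicarboxylate), which inverts the allylic centre to the 6α-(4-nitrobenzoate) F9. Methanolysis (K2CO3, MeOH, 0 °C) returns to the route at 20.

**Step 14.** The acyl transfer may stop at a mixture or run backwards, because the preference for the trans-fused 6α,12-olide over the cis-fused 8β,12-olide is an expectation, not a certainty. Fallback: a directed sequence that does not rest on an equilibrium.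
- Setting out from 20, the C6 hydroxyl is silylated (Et3SiOSO2CF3, 2,6-lutidine) to the triethylsilyl ether F10.
- The lactone is opened with MeNH(OMe)·HCl and AlMe3 to the Weinreb amide F11, which has a free 8β-hydroxyl.
- This is capped as the chloroacetate F12.
- HF·pyridine followed by camphorsulfonic acid removes the triethylsilyl group and closes the lactone onto O6, giving the 8β-chloroacetoxy-6α,12-olide F13.
- Thiourea with NaHCO3 removes the chloroacetate and returns to the route at 21.

**Step 19.** Acid-promoted opening or transannular cyclisation of the epoxide may accompany desilylation, because the oxirane faces C4=C5 across the ring. Fallback: change the order. Setting out from 28, the silyl ether is removed first with HF·pyridine, when no epoxide is present, to give the 3β,14-diol F14. Sharpless epoxidation under the conditions of step 18 then gives 30 directly. This relies on the much faster reaction of the primary allylic alcohol compared with the secondary one, whose alkene bears a cis substituent and an allylic acyloxy group.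

## Further compounds

F1 | step 10 | trimethylsilyl ether of 14 | C[Si](C)(C)O[C@]1(C2=COC(OC)C2)C=C(C)[C@@H](O[Si](C)(C)C(C)(C)C)C[C@@H]1C(=C)COCc3ccc(OC)cc3
F2 | step 10 | trimethylsilyl enol ether of 17 (C6=C7) | COC1C/C(=C(/O[Si](C)(C)C)\C=C(\C)[C@@H](O[Si](C)(C)C(C)(C)C)C/C=C(\COCc3ccc(OC)cc3)C2)[C@@H]2O1
F3 | step 2 | (S)-2-(4-methyl-5-oxocyclohex-3-en-1-yl)allyl acetate | CC1=CC[C@@H](CC1=O)C(=C)COC(C)=O
F4 | step 2 | (S)-5-(3-hydroxyprop-1-en-2-yl)-2-methylcyclohex-2-en-1-one | CC1=CC[C@@H](CC1=O)C(=C)CO
F5 | step 6 | ring epoxide of 7 | C1C2OC2(C)[C@@H](O[Si](C)(C)C(C)(C)C)C[C@@H]1C(=C)COCc3ccc(OC)cc3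
F6 | step 6 | hydroxy selenide from F5 (phenylseleno on C5, hydroxyl on C4) | C1C([Se]c2ccccc2)C(C)(O)[C@@H](O[Si](C)(C)C(C)(C)C)C[C@@H]1C(=C)COCc3ccc(OC)cc3
F7 | step 6 | tertiary allylic alcohol (C4 hydroxyl, C5=C6) | C1=CC(C)(O)[C@@H](O[Si](C)(C)C(C)(C)C)C[C@@H]1C(=C)COCc2ccc(OC)cc2
F8 | step 13 | 6β-epimer of 20 | O[C@H]1/C=C(/C)[C@@H](O[Si](C)(C)C(C)(C)C)C/C=C(\COCc2ccc(OC)cc2)C[C@H]3OC(=O)C[C@@H]13
F9 | step 13 | 6α-(4-nitrobenzoate) of 20 | O=C(O[C@@H]1/C=C(/C)[C@@H](O[Si](C)(C)C(C)(C)C)C/C=C(\COCc2ccc(OC)cc2)C[C@H]3OC(=O)C[C@@H]13)c4ccc(cc4)[N+](=O)[O-]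
F10 | step 14 | 6α-triethylsilyl ether of 20 | CC[Si](CC)(CC)O[C@@H]1/C=C(/C)[C@@H](O[Si](C)(C)C(C)(C)C)C/C=C(\COCc2ccc(OC)cc2)C[C@H]3OC(=O)C[C@@H]13
F11 | step 14 | Weinreb amide with free 8β-hydroxyl | CC[Si](CC)(CC)O[C@@H]1/C=C(/C)[C@@H](O[Si](C)(C)C(C)(C)C)C/C=C(\COCc2ccc(OC)cc2)C[C@@H](O)[C@H]1CC(=O)N(C)OC
F12 | step 14 | 8β-chloroacetate of F11 | CC[Si](CC)(CC)O[C@@H]1/C=C(/C)[C@@H](O[Si](C)(C)C(C)(C)C)C/C=C(\COCc2ccc(OC)cc2)C[C@@H](OC(=O)CCl)[C@H]1CC(=O)N(C)OC
F13 | step 14 | 8β-chloroacetate of 21 | C1C(=O)O[C@@H]2/C=C(/C)[C@@H](O[Si](C)(C)C(C)(C)C)C/C=C(\COCc3ccc(OC)cc3)C[C@@H](OC(=O)CCl)[C@@H]12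
F14 | step 19 | 3β,14-dihydroxy-8β-[(2S)-2-methylbutanoyloxy]germacra-1(10),4,11(13)-trien-6α,12-olide | C=C1C(=O)O[C@@H]2/C=C(/C)[C@@H](O)C/C=C(\CO)C[C@@H](OC(=O)[C@@H](C)CC)[C@@H]12
A1 | alternative 1 | isoxazoline-bridged ten-membered lactone | C1C(=O)O[C@@H]2/C=C(/C)[C@@H](O[Si](C)(C)C(C)(C)C)C[C@@H](O[Si](CC)(CC)CC)C3=NO[C@H](C3)[C@@H]12
A2 | alternative 1 | open-chain C10 aldoxime with vinyl group on C7 | C1C(=O)O[C@H](/C=C(/C)[C@@H](O[Si](C)(C)C(C)(C)C)C[C@@H](O[Si](CC)(CC)CC)C=NO)[C@H]1C=C
A3 | alternative 2 | 3β-acetoxy-14-silyloxy heliangolide with the 1(10)-alkene | C=C1C(=O)O[C@@H]2/C=C(/C)[C@@H](OC(C)=O)C/C=C(\CO[Si](C)(C)C(C)(C)C)C[C@@H](OC(=O)[C@@H](C)CC)[C@@H]12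
A4 | alternative 2 | ten-membered 3,5-diene acrylic acid | C=C(C(=O)O)[C@H]1/C=C\C(C)=C/C/C=C(\CO[Si](C)(C)C(C)(C)C)C[C@H]1OC(=O)[C@@H](C)CC
A5 | alternative 3 | protected 1,10-epoxy germacranolide with C11 still CH2 | C1C(=O)O[C@@H]2/C=C(/C)[C@@H](O[Si](C)(C)C(C)(C)C)C[C@H]3O[C@]3(CO[Si](C)(C)C(C)(C)C)C[C@@H](OCc4ccc(OC)cc4)[C@@H]12
A6 | alternative 3 | C1 thiolanium triflate with C10 ketone | C1C(=O)O[C@H](/C=C(/C)[C@@H](O[Si](C)(C)C(C)(C)C)CC[S+]2CCCC2)[C@H]1[C@H](OCc3ccc(OC)cc3)CC(=O)CO[Si](C)(C)C(C)(C)C.[O-]S(=O)(=O)C(F)(F)F
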